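The flask holds reagent for 0.800 additions per molecule of starting material. I call this ratio c(reagent)/c(starting material) the turnover budget, and I carry it through the argument because each addition costs one reagent.

| flask | starting material | reagent | remark | time |
|---|---|---|---|---|
| dusk | 0.010 M | 0.016 M | run made earlier |  |
| flask | 0.020 M | 0.0160 M |  | 8.0 h |

dusk run (percent of the starting material charged)

| time / min | mono adduct / % | tetra adduct / % |
|---|---|---|
| 6.00 | 14.5 | 0 |
| 20.0 | 25.6 | 1.8 |
| 30.0 | 24.7 | 1.2 |
| 50.0 | 24.5 | 4.4 |
| 80.0 | 21.7 | 5.9 |
| 90.0 | 23.7 | 5.1 |

(scatter of a reading: 1 percentage point)

- the reaction counts as stopped when no species that holds the starting material changes by six tenths of a point or more over the second half of the time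

- at 8.0 h, what has stopped the reaction, if anything has (the reagent has run out first / all of the starting material has reacted / it is still moving)
- amount of mono adduct at 8.0 h, in percent of the starting material charged

I read the dusk table downward. From the row at 50.0 min to the last row, mono adduct goes from 24.5% to 23.7% and tetra adduct from 4.4% to 5.1%. These changes are about the scatter of 1 percentage point, so two rows cannot show that the dusk run has stopped, and I do not count its budget of 1.60 as used. The last row accounts for 0.441 of that budget, counting one turnover per mono adduct and 4 per tetra adduct. The other 1.16 I cannot place: it may be unused reagent or intermediates the table does not show.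

The flask's budget is below one, and every adduct takes at least one addition, so I expect the 0.0160 M of reagent to end first, as the limiting reagent. At the pace of the first dusk row, 14.5% of 0.010 M in 6.00 min, that charge lasts about 1.10 h, shorter than 8.0 h, so I expect it to end inside that time, though this pace need not hold.

For mono adduct I treat additions as random hits, so a budget n leaves a share n·exp(−n) hit once. For dusk at its full budget, which that run need not have used by its last row, this gives 32.3% against 23.7% read, a factor of 0.734 that I keep unexplained. With that factor the flask gets 26.4%.

The forecast differs from my reckoning. It says it is still moving and 10%: “The reagent is nearly spent but not gone”.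

The flask gives the reagent has run out first and 25.4%.

    starting material + reagent → mono adduct + by-product (k = 0.0460 L mol⁻¹ s⁻¹)
    reagent + mono adduct → bis adduct + by-product (k = 0.0680 L mol⁻¹ s⁻¹)
    reagent + bis adduct → triple product + by-product (k = 0.0500 L mol⁻¹ s⁻¹)
    reagent + triple product → tetra adduct + by-product (k = 0.0350 L mol⁻¹ s⁻¹)
    starting material ⇌ dormant form (K = 0.310, k = 0.0100 s⁻¹)

Reagent stands at 0% by 4.00 h, and mono adduct reads 25.4% then and 25.4% at 8.00 h. Counting additions in the end state of the flask, with 2 per bis adduct, 3 per triple product and 4 per tetra adduct, gives 0.800, the budget. The neighbouring flask with 0.050 M of starting material has a budget of 0.320, and the same factor gives 17.1% mono adduct. That neighbour ends with 18.9% mono adduct, reagent at 0% and starting material at 57%.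

Readings and results are calculated from invented constants; scatter was added.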